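**Retrosynthetic overview**
1. Target ⇐ desilylation and Mitsunobu inversion/tigloylation at C8 of a macrocyclic 8-epi alcohol.
2. Ten-membered ring (formed second) ⇐ intramolecular chromium-mediated allylation, C7–C8, of a 3-(bromomethyl)butenolide onto a C8 aldehyde; this also creates the α-methylene lactone.
3. Butenolide ring (formed first) ⇐ ring-closing metathesis of a 2-(bromomethyl)acrylate of the C6 bis-allylic alcohol.
4. Open chain ⇐ C1–C2 ketone synthesis from a C2–C7 alkyllithium and a C8–C10/C1 Weinreb amide.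
5. Stereocentres: C10 by a copper bis(oxazoline) pyruvate aldol (first), C6 by lipase resolution, C7 and C8 in the ring closure (C8 then inverted).

Convention: atom labels C1–C15 are germacranolide numbers (lactone C6–O–C12, ester on C8, ketone C1, tertiary carbinol C10).
Assumption: 4-methyl-5,6-dihydro-2H-pyran-2-one is bought as a catalogue compound, and the (R,R)-ligand in step 2 gives the 2R adduct (its antipode gives 2S).

**Route**

Step 1
Reactants: 1 S-ethyl ethanethioate
Product: 2 [1-(ethylsulfanyl)ethenyl]oxy(trimethyl)silane (ketene silyl thioacetal)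
Conditions: LiN(iPr)2, THF, −78 °C; then Me3SiCl
Reagents that add atoms: chlorotrimethylsilane C[Si](C)(C)Cl
Why: Kinetic deprotonation of the thioester and O-silylation of the lithium enolate (enolate silylation) give the donor for the Mukaiyama aldol.

Step 2
Reactants: 2 ketene silyl thioacetal; 3 methyl pyruvate (methyl 2-oxopropanoate)
Product: 5 methyl (2R)-4-(ethylsulfanyl)-2-hydroxy-2-methyl-4-oxobutanoate, via trimethylsilyl ether 4 (not isolated)
Conditions: Cu(OTf)2 (10 mol %), (R,R)-2,2'-(propane-2,2-diyl)bis(4-tert-butyl-4,5-dihydrooxazole) (11 mol %), THF, −78 °C; then aq. HCl (1 mol/L), THF, rt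
Reagents that add atoms: none
Why: Catalytic enantioselective Mukaiyama aldol addition, in which the pyruvate chelates the divalent copper bis(oxazoline) complex through both carbonyls, the tert-butyl groups shield one ketone face, and attack of 2 on the open face sets the C10 tertiary carbinol as R (typically above 95% ee), the transferred silyl group being removed on acidic work-up.

Step 3
Reactants: 5 hydroxy thioester
Product: 6 methyl (2R)-4-(ethylsulfanyl)-2-methyl-4-oxo-2-[(triethylsilyl)oxy]butanoate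
Conditions: Et3SiOTf, 2,6-lutidine, CH2Cl2, 0 °C → rt
Reagents that add atoms: triethylsilyl trifluoromethanesulfonate CC[Si](CC)(CC)OS(=O)(=O)C(F)(F)F
Why: Silyl ether protection of the tertiary alcohol with a silyl triflate and a hindered base blocks retro-aldol and β-elimination in the later aldehyde and ketone stages.

Step 4
Reactants: 6 silyl ether thioester
Product: 7 methyl (2R)-2-methyl-4-oxo-2-[(triethylsilyl)oxy]butanoate
Conditions: Et3SiH, 10% Pd/C, acetone, rt
Reagents that add atoms: none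
Why: Fukuyama reduction, in which zerovalent palladium inserts into the carbon–sulfur bond and the silane delivers hydride, gives the C8 aldehyde without touching the methyl ester or the silyl ether.

Step 5
Reactants: 7 aldehyde ester
Product: 8 methyl (2R)-4,4-dimethoxy-2-methyl-2-[(triethylsilyl)oxy]butanoate
Conditions: HC(OMe)3, PPTS (cat.), MeOH, rt
Reagents that add atoms: trimethyl orthoformate COC(OC)OC
Why: Acid-catalysed acetalisation with the orthoformate as water scavenger masks the C8 aldehyde as a dimethyl acetal that is stable to bases and organometallics.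

Step 6
Reactants: 8 acetal ester
Product: 9 (2R)-N,4,4-trimethoxy-N,2-dimethyl-2-[(triethylsilyl)oxy]butanamide (Weinreb amide)
Conditions: MeNH(OMe)·HCl, iPrMgCl, THF, −20 → 0 °C
Reagents that add atoms: N,O-dimethylhydroxylamine hydrochloride CNOC.Cl
Why: Weinreb amide formation by the chloromagnesium amide of N,O-dimethylhydroxylamine prepares C1 for a single addition of a carbon nucleophile.

Step 7
Reactants: 10 4-methyl-5,6-dihydro-2H-pyran-2-one
Product: 11 4-methyl-5,6-dihydro-2H-pyran-2-ol (lactol)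
Conditions: iBu2AlH (1.1 equiv), CH2Cl2, −78 °C; aq. sodium potassium tartrate
Reagents that add atoms: none
Why: Half-reduction of the lactone stops at the lactol because the aluminium hemiacetal is stable at −78 °C, and the ring still fixes the cis geometry of the future C4=C5 bond.

Step 8
Reactants: 11 lactol; 12 vinylmagnesium bromide
Product: 13 rac-(4Z)-5-methylhepta-1,4-diene-3,7-diol
Conditions: 12 (3 equiv), THF, −20 → 0 °C; aq. NH4Cl
Reagents that add atoms: none
Why: Grignard 1,2-addition to the ring-opened hydroxy-enal form of the lactol gives the bis-allylic carbinol as a racemate at C6, with the Z olefin inherited from the six-membered ring.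

Step 9
Reactants: 13 racemic diol
Product: 14 rac-(3Z)-5-hydroxy-3-methylhepta-3,6-dien-1-yl 4-methylbenzenesulfonate
Conditions: TsCl (1.05 equiv), pyridine, CH2Cl2, −10 °C
Reagents that add atoms: 4-methylbenzenesulfonyl chloride Cc1ccc(cc1)S(Cl)(=O)=O
Why: Selective sulfonylation works because the unhindered primary hydroxyl reacts much faster than the secondary bis-allylic one at low temperature.

Step 10
Reactants: 14 racemic hydroxy tosylate
Product: 15 (3Z,5S)-5-hydroxy-3-methylhepta-3,6-dien-1-yl 4-methylbenzenesulfonate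
Conditions: immobilised Candida antarctica lipase B, vinyl acetate, MTBE, 30 °C, to about 55% conversion
Reagents that add atoms: none
Why: Enzymatic kinetic resolution by a lipase (a serine hydrolase, EC 3.1.1.3) follows the Kazlauskas rule with vinyl as the medium and the Z-alkenyl chain as the large group, so the 5R alcohol is acetylated and the 5S alcohol, which carries the future C6 configuration, is recovered in high ee.

Step 11
Reactants: 15 (S)-hydroxy tosylate
Product: 16 (3Z,5S)-3-methyl-5-[(trimethylsilyl)oxy]hepta-3,6-dien-1-yl 4-methylbenzenesulfonate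
Conditions: Me3SiCl, imidazole, CH2Cl2, 0 °C
Reagents that add atoms: chlorotrimethylsilane C[Si](C)(C)Cl
Why: Silylation gives a temporary trimethylsilyl ether that survives organolithium chemistry and prevents intramolecular O-alkylation to a dihydropyran.

Step 12
Reactants: 16 silyl ether tosylate
Product: 17 {[(3S,4Z)-7-iodo-5-methylhepta-1,4-dien-3-yl]oxy}(trimethyl)silane
Conditions: NaI, NaHCO3, acetone, 40 °C
Reagents that add atoms: sodium iodide [Na+].[I-]
Why: Finkelstein reaction, an SN2 displacement of the primary tosylate by iodide, gives the precursor for halogen–lithium exchange.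

Step 13
Reactants: 17 silyl ether iodide; 9 Weinreb amide
Product: 20 (3R,7Z,9S)-9-hydroxy-1,1-dimethoxy-3,7-dimethyl-3-[(triethylsilyl)oxy]undeca-7,10-dien-4-one, via alkyllithium 18 (not isolated), via bis-silyl ketone 19 (not isolated)
Conditions: t-BuLi (2.1 equiv), Et2O–pentane, −78 °C; then 9, THF, −78 → −20 °C; aq. NH4Cl; then K2CO3, MeOH, 0 °C
Reagents that add atoms: none
Why: Lithium–iodine exchange followed by Weinreb ketone synthesis forms the C1–C2 bond with a single addition because the chelated tetrahedral intermediate survives until the quench, and mild methanolysis then frees the C6 hydroxyl while the tertiary triethylsilyl ether and the acetal stay.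

Step 14
Reactants: 20 hydroxy ketone; 21 2-(bromomethyl)prop-2-enoic acid
Product: 22 (3S,4Z,9R)-11,11-dimethoxy-5,9-dimethyl-8-oxo-9-[(triethylsilyl)oxy]undeca-1,4-dien-3-yl 2-(bromomethyl)prop-2-enoate
Conditions: N,N'-dicyclohexylcarbodiimide, DMAP (5 mol %), CH2Cl2, −20 → 0 °C
Reagents that add atoms: none
Why: Steglich-type carbodiimide esterification attaches the acrylate carrying C11, C12 and C13 under conditions mild enough for the bis-allylic alcohol.

Step 15
Reactants: 22 bis-allylic acrylate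
Product: 23 (5R)-3-(bromomethyl)-5-[(1Z,6R)-8,8-dimethoxy-2,6-dimethyl-5-oxo-6-[(triethylsilyl)oxy]oct-1-en-1-yl]furan-2(5H)-one
Conditions: second-generation Grubbs catalyst RuCl2(=CHPh)(PCy3)(SIMes) (10 mol %), toluene (0.005 mol/L), 70 °C
Reagents that add atoms: none
Why: Ring-closing metathesis starts at the monosubstituted vinyl group and closes onto the acrylate to give the five-membered 3-(bromomethyl)butenolide with loss of ethene, leaving the trisubstituted C4=C5 olefin and the C6 configuration untouched.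

Step 16
Reactants: 23 butenolide acetal
Product: 24 (5R)-3-(bromomethyl)-5-[(1Z,6R)-2,6-dimethyl-5,8-dioxo-6-[(triethylsilyl)oxy]oct-1-en-1-yl]furan-2(5H)-one
Conditions: PPTS, acetone–H2O (10:1), 45 °C
Reagents that add atoms: water O
Why: Mild acid hydrolysis of the dimethyl acetal releases the C8 aldehyde only after the acid-sensitive bis-allylic ester has become the robust butenolide.

Step 17
Reactants: 24 bromomethylbutenolide aldehyde
Product: 26 (3aR,4S,6R,10Z,11aR)-4-hydroxy-6,10-dimethyl-3-methylidene-6-[(triethylsilyl)oxy]-3a,4,5,6,8,9-hexahydrocyclodeca[b]furan-2,7(3H,11aH)-dione, via allylchromium dichloride 25 (not isolated)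
Conditions: CrCl2 (8 equiv), THF (0.002 mol/L, slow addition of 24), rt; aq. NH4Cl
Reagents that add atoms: none
Why: Intramolecular Nozaki–Hiyama–Kishi (Barbier-type) allylation, in which divalent chromium makes an allylchromium species that adds through C7 to the aldehyde only, via a chair transition state with C7–C8 forming anti to the C5 substituent of the butenolide (trans-lactone, C7 R) and the aldehyde chain pseudo-equatorial away from the lactone (7,8-anti, C8 S), closes the ten-membered ring and creates the α-methylene lactone.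

Step 18
Reactants: 26 macrocyclic 8S alcohol; 27 tiglic acid [(2E)-2-methylbut-2-enoic acid]
Product: 28 (3aR,4R,6R,10Z,11aR)-6,10-dimethyl-3-methylidene-2,7-dioxo-6-[(triethylsilyl)oxy]-2,3,3a,4,5,6,7,8,9,11a-decahydrocyclodeca[b]furan-4-yl (2E)-2-methylbut-2-enoate
Conditions: PPh3, DIAD (betaine pre-formed), toluene, 0 °C → rt
Reagents that add atoms: none
Why: Mitsunobu esterification activates the C8 alcohol as an alkoxyphosphonium ion that tiglate displaces by SN2 with inversion, turning the 8S alcohol into the 8R tiglate of the target.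

Step 19
Reactants: 28 silyl ether tiglate
Product: 29 (3aR,4R,6R,10Z,11aR)-6-hydroxy-6,10-dimethyl-3-methylidene-2,7-dioxo-2,3,3a,4,5,6,7,8,9,11a-decahydrocyclodeca[b]furan-4-yl (2E)-2-methylbut-2-enoate (target)
Conditions: HF·pyridine, pyridine, THF, 0 °C → rt
Reagents that add atoms: none
Why: Fluoride-mediated desilylation under buffered, weakly acidic conditions removes the tertiary triethylsilyl ether without affecting the α-methylene lactone, the tiglate or the α-ketol.

**Compound list**
1 | S-ethyl ethanethioate | CC(=O)SCC | starting material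
2 | [1-(ethylsulfanyl)ethenyl]oxy(trimethyl)silane | C=C(O[Si](C)(C)C)SCC | intermediate
3 | methyl pyruvate | CC(=O)C(=O)OC | starting material
4 | methyl (2R)-4-(ethylsulfanyl)-2-methyl-4-oxo-2-[(trimethylsilyl)oxy]butanoate | COC(=O)[C@](C)(O[Si](C)(C)C)CC(=O)SCC | intermediate
5 | methyl (2R)-4-(ethylsulfanyl)-2-hydroxy-2-methyl-4-oxobutanoate | COC(=O)[C@](C)(O)CC(=O)SCC | intermediate
6 | methyl (2R)-4-(ethylsulfanyl)-2-methyl-4-oxo-2-[(triethylsilyl)oxy]butanoate | COC(=O)[C@](C)(O[Si](CC)(CC)CC)CC(=O)SCC | intermediate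
7 | methyl (2R)-2-methyl-4-oxo-2-[(triethylsilyl)oxy]butanoate | COC(=O)[C@](C)(O[Si](CC)(CC)CC)CC=O | intermediate
8 | methyl (2R)-4,4-dimethoxy-2-methyl-2-[(triethylsilyl)oxy]butanoate | COC(=O)[C@](C)(O[Si](CC)(CC)CC)CC(OC)OC | intermediate
9 | (2R)-N,4,4-trimethoxy-N,2-dimethyl-2-[(triethylsilyl)oxy]butanamide | CON(C)C(=O)[C@](C)(O[Si](CC)(CC)CC)CC(OC)OC | intermediate
10 | 4-methyl-5,6-dihydro-2H-pyran-2-one | CC1=CC(=O)OCC1 | starting material
11 | 4-methyl-5,6-dihydro-2H-pyran-2-ol | CC1=CC(O)OCC1 | intermediate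
12 | vinylmagnesium bromide | C=C[Mg]Br | starting material
13 | rac-(4Z)-5-methylhepta-1,4-diene-3,7-diol | C=CC(O)/C=C(/C)CCO | intermediate
14 | rac-(3Z)-5-hydroxy-3-methylhepta-3,6-dien-1-yl 4-methylbenzenesulfonate | C=CC(O)/C=C(/C)CCOS(=O)(=O)c1ccc(C)cc1 | intermediate
15 | (3Z,5S)-5-hydroxy-3-methylhepta-3,6-dien-1-yl 4-methylbenzenesulfonate | C=C[C@H](O)/C=C(/C)CCOS(=O)(=O)c1ccc(C)cc1 | intermediate
16 | (3Z,5S)-3-methyl-5-[(trimethylsilyl)oxy]hepta-3,6-dien-1-yl 4-methylbenzenesulfonate | C=C[C@H](O[Si](C)(C)C)/C=C(/C)CCOS(=O)(=O)c1ccc(C)cc1 | intermediate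
17 | {[(3S,4Z)-7-iodo-5-methylhepta-1,4-dien-3-yl]oxy}(trimethyl)silane | C=C[C@H](O[Si](C)(C)C)/C=C(/C)CCI | intermediate
18 | [(3Z,5S)-3-methyl-5-[(trimethylsilyl)oxy]hepta-3,6-dien-1-yl]lithium | C=C[C@H](O[Si](C)(C)C)/C=C(/C)CC[Li] | intermediate
19 | (3R,7Z,9S)-1,1-dimethoxy-3,7-dimethyl-3-[(triethylsilyl)oxy]-9-[(trimethylsilyl)oxy]undeca-7,10-dien-4-one | C=C[C@H](O[Si](C)(C)C)/C=C(/C)CCC(=O)[C@](C)(O[Si](CC)(CC)CC)CC(OC)OC | intermediate
20 | (3R,7Z,9S)-9-hydroxy-1,1-dimethoxy-3,7-dimethyl-3-[(triethylsilyl)oxy]undeca-7,10-dien-4-one | C=C[C@H](O)/C=C(/C)CCC(=O)[C@](C)(O[Si](CC)(CC)CC)CC(OC)OC | intermediate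
21 | 2-(bromomethyl)prop-2-enoic acid | C=C(CBr)C(=O)O | starting material
22 | (3S,4Z,9R)-11,11-dimethoxy-5,9-dimethyl-8-oxo-9-[(triethylsilyl)oxy]undeca-1,4-dien-3-yl 2-(bromomethyl)prop-2-enoate | C=C[C@H](OC(=O)C(=C)CBr)/C=C(/C)CCC(=O)[C@](C)(O[Si](CC)(CC)CC)CC(OC)OC | intermediate
23 | (5R)-3-(bromomethyl)-5-[(1Z,6R)-8,8-dimethoxy-2,6-dimethyl-5-oxo-6-[(triethylsilyl)oxy]oct-1-en-1-yl]furan-2(5H)-one | BrCC1=C[C@@H](/C=C(/C)CCC(=O)[C@](C)(O[Si](CC)(CC)CC)CC(OC)OC)OC1=O | intermediate
24 | (5R)-3-(bromomethyl)-5-[(1Z,6R)-2,6-dimethyl-5,8-dioxo-6-[(triethylsilyl)oxy]oct-1-en-1-yl]furan-2(5H)-one | BrCC1=C[C@@H](/C=C(/C)CCC(=O)[C@](C)(O[Si](CC)(CC)CC)CC=O)OC1=O | intermediate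
25 | dichloro{[(5R)-5-[(1Z,6R)-2,6-dimethyl-5,8-dioxo-6-[(triethylsilyl)oxy]oct-1-en-1-yl]-2-oxo-2,5-dihydrofuran-3-yl]methyl}chromium (trivalent chromium) | Cl[Cr](Cl)CC1=C[C@@H](/C=C(/C)CCC(=O)[C@](C)(O[Si](CC)(CC)CC)CC=O)OC1=O | intermediate
26 | (3aR,4S,6R,10Z,11aR)-4-hydroxy-6,10-dimethyl-3-methylidene-6-[(triethylsilyl)oxy]-3a,4,5,6,8,9-hexahydrocyclodeca[b]furan-2,7(3H,11aH)-dione | C=C1C(=O)O[C@@H]2/C=C(/C)CCC(=O)[C@](C)(O[Si](CC)(CC)CC)C[C@H](O)[C@@H]12 | intermediate
27 | tiglic acid, (2E)-2-methylbut-2-enoic acid | C/C=C(\C)C(=O)O | starting material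
28 | (3aR,4R,6R,10Z,11aR)-6,10-dimethyl-3-methylidene-2,7-dioxo-6-[(triethylsilyl)oxy]-2,3,3a,4,5,6,7,8,9,11a-decahydrocyclodeca[b]furan-4-yl (2E)-2-methylbut-2-enoate | C=C1C(=O)O[C@@H]2/C=C(/C)CCC(=O)[C@](C)(O[Si](CC)(CC)CC)C[C@@H](OC(=O)/C(C)=C/C)[C@@H]12 | intermediate
29 | (3aR,4R,6R,10Z,11aR)-6-hydroxy-6,10-dimethyl-3-methylidene-2,7-dioxo-2,3,3a,4,5,6,7,8,9,11a-decahydrocyclodeca[b]furan-4-yl (2E)-2-methylbut-2-enoate | C=C1C(=O)O[C@@H]2/C=C(/C)CCC(=O)[C@](C)(O)C[C@@H](OC(=O)/C(C)=C/C)[C@@H]12 | target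

**Totals and risks**

Total steps: 19. Longest linear sequence: 13 steps (steps 7–19 from compound 10; the branch from compound 1, steps 1–6 and 13–19, is equally long).

Steps most likely to fail:

Step 17, the macrocyclisation. The ten-membered ring is strained, so oligomerisation and protodemetalation of 25 compete, and the C7/C8 selectivity rests on a transition-state model rather than on a tested case. The fallback sets out from 23 and returns at 26. The allylic bromide of 23 is converted with bis(pinacolato)diboron and Pd2(dba)3 in toluene/DMSO at 50 °C into 2-{[(5R)-5-[(1Z,6R)-8,8-dimethoxy-2,6-dimethyl-5-oxo-6-[(triethylsilyl)oxy]oct-1-en-1-yl]-2-oxo-2,5-dihydrofuran-3-yl]methyl}-4,4,5,5-tetramethyl-1,3,2-dioxaborolane F1. Its acetal is hydrolysed with PPTS in wet acetone to the corresponding 5,8-dioxo allylboronate aldehyde F2. F2 is then cyclised by intramolecular allylboration at high dilution (toluene, 60 °C, or Sc(OTf)3 as catalyst at −20 °C). This closed-transition-state allylation needs no reducing metal, cannot be quenched by protonation of a carbon–metal bond, and after aqueous work-up should give the same 7,8-anti alcohol 26.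

Step 18, the Mitsunobu inversion. The C8 alcohol is a hindered ring alcohol, elimination toward C7 or C9 can compete, and the phosphine can add to the α-methylene lactone. The fallback sets out from 26 and returns at 28. Compound 26 is sulfonylated with chloromethanesulfonyl chloride and pyridine in CH2Cl2 at 0 °C, with retention, to (3aS,4S,6R,10Z,11aR)-6,10-dimethyl-3-methylidene-2,7-dioxo-6-[(triethylsilyl)oxy]-2,3,3a,4,5,6,7,8,9,11a-decahydrocyclodeca[b]furan-4-yl chloromethanesulfonate F3. The isolated sulfonate is displaced by caesium tiglate (from 27 and Cs2CO3) with 18-crown-6 in toluene at 50 °C. This SN2 reaction with a better leaving group and a free carboxylate gives 28 with inversion and uses no phosphine or azo reagent.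

Step 15, the metathesis. The bis-allylic bromomethylacrylate 22 can ionise or rearrange, the allylic bromide can degrade the ruthenium carbene, and closure to a trisubstituted olefin is slow. The fallback sets out from 20 and returns at 23; it carries the allylic oxygen through the metathesis and introduces bromide afterwards. Compound 20 is esterified (carbodiimide, DMAP) with 2-{[(4-methoxybenzyl)oxy]methyl}prop-2-enoic acid to (3S,4Z,9R)-11,11-dimethoxy-5,9-dimethyl-8-oxo-9-[(triethylsilyl)oxy]undeca-1,4-dien-3-yl 2-{[(4-methoxybenzyl)oxy]methyl}prop-2-enoate F4. Ring-closing metathesis with the same ruthenium catalyst gives (5R)-5-[(1Z,6R)-8,8-dimethoxy-2,6-dimethyl-5-oxo-6-[(triethylsilyl)oxy]oct-1-en-1-yl]-3-{[(4-methoxybenzyl)oxy]methyl}furan-2(5H)-one F5. DDQ in CH2Cl2/pH 7 buffer removes the benzyl ether to give (5R)-3-(hydroxymethyl)-5-[(1Z,6R)-8,8-dimethoxy-2,6-dimethyl-5-oxo-6-[(triethylsilyl)oxy]oct-1-en-1-yl]furan-2(5H)-one F6. An Appel bromination (CBr4, PPh3, CH2Cl2, 0 °C) then gives 23.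

**Further compounds**
F1 | step 17 | 2-{[(5R)-5-[(1Z,6R)-8,8-dimethoxy-2,6-dimethyl-5-oxo-6-[(triethylsilyl)oxy]oct-1-en-1-yl]-2-oxo-2,5-dihydrofuran-3-yl]methyl}-4,4,5,5-tetramethyl-1,3,2-dioxaborolane | CC1(C)OB(CC2=C[C@@H](/C=C(/C)CCC(=O)[C@](C)(O[Si](CC)(CC)CC)CC(OC)OC)OC2=O)OC1(C)C
F2 | step 17 | 2-{[(5R)-5-[(1Z,6R)-2,6-dimethyl-5,8-dioxo-6-[(triethylsilyl)oxy]oct-1-en-1-yl]-2-oxo-2,5-dihydrofuran-3-yl]methyl}-4,4,5,5-tetramethyl-1,3,2-dioxaborolane | CC1(C)OB(CC2=C[C@@H](/C=C(/C)CCC(=O)[C@](C)(O[Si](CC)(CC)CC)CC=O)OC2=O)OC1(C)C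
F3 | step 18 | (3aS,4S,6R,10Z,11aR)-6,10-dimethyl-3-methylidene-2,7-dioxo-6-[(triethylsilyl)oxy]-2,3,3a,4,5,6,7,8,9,11a-decahydrocyclodeca[b]furan-4-yl chloromethanesulfonate | C=C1C(=O)O[C@@H]2/C=C(/C)CCC(=O)[C@](C)(O[Si](CC)(CC)CC)C[C@H](OS(=O)(=O)CCl)[C@@H]12
F4 | step 15 | (3S,4Z,9R)-11,11-dimethoxy-5,9-dimethyl-8-oxo-9-[(triethylsilyl)oxy]undeca-1,4-dien-3-yl 2-{[(4-methoxybenzyl)oxy]methyl}prop-2-enoate | C=C[C@H](OC(=O)C(=C)COCc1ccc(OC)cc1)/C=C(/C)CCC(=O)[C@](C)(O[Si](CC)(CC)CC)CC(OC)OC
F5 | step 15 | (5R)-5-[(1Z,6R)-8,8-dimethoxy-2,6-dimethyl-5-oxo-6-[(triethylsilyl)oxy]oct-1-en-1-yl]-3-{[(4-methoxybenzyl)oxy]methyl}furan-2(5H)-one | COc1ccc(COCC2=C[C@@H](/C=C(/C)CCC(=O)[C@](C)(O[Si](CC)(CC)CC)CC(OC)OC)OC2=O)cc1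
F6 | step 15 | (5R)-3-(hydroxymethyl)-5-[(1Z,6R)-8,8-dimethoxy-2,6-dimethyl-5-oxo-6-[(triethylsilyl)oxy]oct-1-en-1-yl]furan-2(5H)-one | OCC1=C[C@@H](/C=C(/C)CCC(=O)[C@](C)(O[Si](CC)(CC)CC)CC(OC)OC)OC1=O
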